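The dihydrofuran ring (O1, C2, C3, C3a, C7a) is traced back to the pyranone ring of a flavanone. The feature used: C3 bears one exocyclic carbon (CH2OH) beside the C3–C3a bond, and this carbon is the former C4 carbonyl. In the precursor, a (2S)-flavanone with ring B masked as a pivalate, trivalent iodine in trimethyl orthoformate induces a 1,2-shift of arene carbon C4a (later C3a) from C4 to C3. This forms C3–C3a, contracts the six-membered ring to the five-membered one, expels C4 as a methyl ester and sets C3 trans to C2 in one operation. The flavanone arises by enantioselective arylation of a chromone; one LiAlH4 reduction unveils both alcohols and the phenol.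

Key step: step 7

Assumption: the facial sense of the pyridine-oxazoline palladium catalyst on chromones is taken to follow its sense on cyclic enones. This calls for the (R)-ligand to reach the (2S)-flavanone. If the sense proves opposite, the (S)-ligand is used.

Step 1
Reactants: 1 1-(2-hydroxy-3-methoxyphenyl)ethan-1-one
Product: 2 1-(5-bromo-2-hydroxy-3-methoxyphenyl)ethan-1-one
Conditions: NBS, MeCN, 0 °C to rt
Reagents that add atoms: N-bromosuccinimide, O=C1CCC(=O)N1Br
Why: Electrophilic aromatic bromination goes to C5, which is para to the free phenol and meta to the acetyl group, so both directors converge there.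

Step 2
Reactants: 2 1-(5-bromo-2-hydroxy-3-methoxyphenyl)ethan-1-one
Product: 4 6-bromo-8-methoxy-4H-chromen-4-one, via enaminone 3 (not isolated)
Conditions: DMF-DMA, toluene, 100 °C; concentrate; then conc. HCl, CH2Cl2, 40 °C
Reagents that add atoms: N,N-dimethylformamide dimethyl acetal, COC(OC)N(C)C
Why: The methyl ketone condenses with the amide acetal to the enaminone, and acid then drives addition-elimination of the phenol with loss of dimethylamine, which is the standard enaminone synthesis of chromones.

Step 3
Reactants: 4 6-bromo-8-methoxy-4H-chromen-4-one; 5 methyl 3-bromopropanoate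
Product: 7 methyl 3-(8-methoxy-4-oxo-4H-chromen-6-yl)propanoate, via alkylzinc bromide 6 (not isolated)
Conditions: 5, Zn dust, LiCl, TMSCl (cat.), THF, 40 °C; then 4, Pd(OAc)2 (cat.), SPhos, THF, rt
Reagents that add atoms: zinc, [Zn] (its atom stays only in intermediate 6)
Why: In this Negishi coupling the ester-bearing alkylzinc halide is too mild to add to the chromone, and the bulky biaryl phosphine favours reductive elimination over β-hydride elimination.

Step 4
Reactants: 8 4-bromo-2,6-dimethoxyphenol
Product: 9 4-bromo-2,6-dimethoxyphenyl 2,2-dimethylpropanoate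
Conditions: PivCl, Et3N, DMAP (cat.), CH2Cl2, 0 °C to rt
Reagents that add atoms: pivaloyl chloride, CC(C)(C)C(=O)Cl
Why: DMAP-catalysed O-acylation installs a pivalate, which withstands acid and oxidant, lowers the donor power of ring B and is removed in the final hydride reduction.

Step 5
Reactants: 9 4-bromo-2,6-dimethoxyphenyl 2,2-dimethylpropanoate
Product: 10 [3,5-dimethoxy-4-(pivaloyloxy)phenyl]boronic acid
Conditions: B2(OH)4, Pd(OAc)2 (cat.), XPhos, KOAc, EtOH, 80 °C
Reagents that add atoms: tetrahydroxydiboron, OB(O)B(O)O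
Why: Palladium-catalysed Miyaura-type borylation with tetrahydroxydiboron gives the free boronic acid directly, and the acetate base leaves the hindered aryl ester intact.

Step 6
Reactants: 7 methyl 3-(8-methoxy-4-oxo-4H-chromen-6-yl)propanoate; 10 [3,5-dimethoxy-4-(pivaloyloxy)phenyl]boronic acid
Product: 11 methyl 3-[(2S)-2-[3,5-dimethoxy-4-(pivaloyloxy)phenyl]-8-methoxy-4-oxo-3,4-dihydro-2H-chromen-6-yl]propanoate
Conditions: Pd(OCOCF3)2 (cat.), (R)-t-BuPyOx [(R)-4-tert-butyl-2-(pyridin-2-yl)-4,5-dihydrooxazole] (cat.), NH4PF6, H2O, ClCH2CH2Cl, 60 °C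
Reagents that add atoms: none
Why: This is the enantioselective conjugate addition of an arylboronic acid to a chromone by a cationic divalent palladium pyridine-oxazoline complex, in which transmetalation is followed by migratory insertion of C2=C3 on the face left open by the tert-butyl group (setting C2 as S) and by base-free protonolysis that avoids racemisation through ring opening.

Step 7
Reactants: 11 methyl 3-[(2S)-2-[3,5-dimethoxy-4-(pivaloyloxy)phenyl]-8-methoxy-4-oxo-3,4-dihydro-2H-chromen-6-yl]propanoate
Product: 14 methyl (2S,3S)-2-[3,5-dimethoxy-4-(pivaloyloxy)phenyl]-7-methoxy-5-(3-methoxy-3-oxopropyl)-2,3-dihydro-1-benzofuran-3-carboxylate, via enol ether 12 (not isolated), via iodane ketal 13 (not isolated)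
Conditions: PhI(OAc)2, H2SO4 (cat.), HC(OMe)3, 0 °C to rt
Reagents that add atoms: trimethyl orthoformate, COC(OC)OC; (diacetoxyiodo)benzene, CC(=O)OI(OC(C)=O)c1ccccc1 (its atoms stay only in intermediate 13)
Why: Acid and HC(OMe)3 turn the C4 ketone into enol ether 12, trivalent iodine attacks its C3 on the face anti to the C2 aryl group, and methanol adds at C4 to give the 2,3-trans iodane ketal 13. Its equatorial C3–I bond is antiperiplanar to the ring bond C4–C4a, so C4a (the later C3a), pushed by the two ketal oxygens, shifts from C4 to C3 through a spiro phenonium ion while PhI leaves, and the dimethoxycarbenium ion left at C4 is demethylated to the methyl ester. The closest known reaction type is this very one, the hypervalent iodine (or thallium trinitrate) oxidative ring contraction of flavanones to methyl trans-2-aryl-2,3-dihydrobenzofuran-3-carboxylates, a 1,2-aryl shift of an α-functionalised aryl ketal. The dihydrofuran ring (O1, C2, C3, C3a, C7a) closes by six-to-five ring contraction, formally a 3-exo-tet ipso attack of C4a on C3 followed by cleavage of C4–C4a, which turns C4 into the exocyclic ester carbon. C2 is not touched, and C3 is set by substrate control from C2: anti iodination followed by inversion in the shift places CO2Me trans to the aryl group (2S,3S), which is also the more stable arrangement. The step needs ring A to migrate rather than ring B (isoflavone path), H-2 to stay (flavone path) and C2–O1 not to ionise (racemisation): C4a is ortho to the donor O1, whereas C1' of ring B has only meta methoxy groups and a para acyloxy group, and full ketalisation in the orthoformate blocks enone formation.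

Step 8
Reactants: 14 methyl (2S,3S)-2-[3,5-dimethoxy-4-(pivaloyloxy)phenyl]-7-methoxy-5-(3-methoxy-3-oxopropyl)-2,3-dihydro-1-benzofuran-3-carboxylate
Product: 15 4-[(2S,3R)-3-(hydroxymethyl)-5-(3-hydroxypropyl)-7-methoxy-2,3-dihydro-1-benzofuran-2-yl]-2,6-dimethoxyphenol
Conditions: LiAlH4, THF, 0 °C to rt; mildly acidic aqueous work-up
Reagents that add atoms: none
Why: LiAlH4 ester reduction takes down both methyl esters and the aryl pivalate in one operation and should outrun deprotonation at C3, as is usual for 2-aryl-2,3-dihydrobenzofuran-3-carboxylates, so C2 and C3 are kept (the C3 descriptor changes from S to R through priorities only).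

Compound list
1 | 1-(2-hydroxy-3-methoxyphenyl)ethan-1-one | CC(=O)c1cccc(OC)c1O | starting material
2 | 1-(5-bromo-2-hydroxy-3-methoxyphenyl)ethan-1-one | CC(=O)c1cc(Br)cc(OC)c1O | intermediate
3 | (E)-1-(5-bromo-2-hydroxy-3-methoxyphenyl)-3-(dimethylamino)prop-2-en-1-one | CN(C)/C=C/C(=O)c1cc(Br)cc(OC)c1O | intermediate
4 | 6-bromo-8-methoxy-4H-chromen-4-one | O=c1ccoc2c(OC)cc(Br)cc12 | intermediate
5 | methyl 3-bromopropanoate | COC(=O)CCBr | starting material
6 | (3-methoxy-3-oxopropyl)zinc bromide | COC(=O)CC[Zn]Br | intermediate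
7 | methyl 3-(8-methoxy-4-oxo-4H-chromen-6-yl)propanoate | COC(=O)CCc1cc(OC)c2occc(=O)c2c1 | intermediate
8 | 4-bromo-2,6-dimethoxyphenol | COc1cc(Br)cc(OC)c1O | starting material
9 | 4-bromo-2,6-dimethoxyphenyl 2,2-dimethylpropanoate | COc1cc(Br)cc(OC)c1OC(=O)C(C)(C)C | intermediate
10 | [3,5-dimethoxy-4-(pivaloyloxy)phenyl]boronic acid | COc1cc(B(O)O)cc(OC)c1OC(=O)C(C)(C)C | intermediate
11 | methyl 3-[(2S)-2-[3,5-dimethoxy-4-(pivaloyloxy)phenyl]-8-methoxy-4-oxo-3,4-dihydro-2H-chromen-6-yl]propanoate | COC(=O)CCc1cc(OC)c2O[C@@H](CC(=O)c2c1)c1cc(OC)c(OC(=O)C(C)(C)C)c(OC)c1 | intermediate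
12 | methyl 3-[(2S)-2-[3,5-dimethoxy-4-(pivaloyloxy)phenyl]-4,8-dimethoxy-2H-chromen-6-yl]propanoate | COC(=O)CCc1cc(OC)c2O[C@@H](C=C(OC)c2c1)c1cc(OC)c(OC(=O)C(C)(C)C)c(OC)c1 | intermediate
13 | methyl 3-[(2R,3R)-3-[acetoxy(phenyl)-λ3-iodanyl]-2-[3,5-dimethoxy-4-(pivaloyloxy)phenyl]-4,4,8-trimethoxy-3,4-dihydro-2H-chromen-6-yl]propanoate (2,3-trans; the C2 descriptor changes through priorities only) | COC(=O)CCc1cc(OC)c2O[C@@H]([C@@H](I(OC(C)=O)c3ccccc3)C(OC)(OC)c2c1)c1cc(OC)c(OC(=O)C(C)(C)C)c(OC)c1 | intermediate
14 | methyl (2S,3S)-2-[3,5-dimethoxy-4-(pivaloyloxy)phenyl]-7-methoxy-5-(3-methoxy-3-oxopropyl)-2,3-dihydro-1-benzofuran-3-carboxylate (2,3-trans) | COc1cc([C@H]2Oc3c(OC)cc(CCC(=O)OC)cc3[C@@H]2C(=O)OC)cc(OC)c1OC(=O)C(C)(C)C | intermediate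
15 | 4-[(2S,3R)-3-(hydroxymethyl)-5-(3-hydroxypropyl)-7-methoxy-2,3-dihydro-1-benzofuran-2-yl]-2,6-dimethoxyphenol | COc1cc([C@H]2Oc3c(OC)cc(CCCO)cc3[C@@H]2CO)cc(OC)c1O | target

Total step count: 8
Longest linear sequence: 6 (steps 1, 2, 3, 6, 7, 8)

Steps most likely to fail

Step 7. Ring B may migrate in competition with ring A. H-2 may be lost to give the enone, methanol may substitute at C3, or the trivalent iodine reagent may degrade the electron-rich arenes.

Step 6. Facial selectivity may be poor, or enantiopurity may erode through reversible opening of the pyranone ring at the reaction temperature. The fallback is a racemic addition followed by kinetic resolution, and it sets out from 7 and 10.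
- Conjugate addition with Pd(OCOCF3)2 and achiral 2,2'-bipyridine under otherwise the same regime gives the racemic flavanone F1.
- Asymmetric transfer hydrogenation with RuCl[(R,R)-TsDPEN](p-cymene) and HCO2H/Et3N in EtOAc is stopped near half conversion.
- This should reduce the (2R)-enantiomer to the cis-(2R,4R)-flavan-4-ol F2 and leave the (2S)-ketone.
- The (2S)-ketone is separated by chromatography and is 11.

Step 3. The bromide may undergo hydrodebromination, the alkylpalladium intermediate may undergo β-hydride elimination, or the organometallic may attack C2 of the chromone. The fallback installs the chain before the heterocycle by Heck reaction and hydrogenation, and it sets out from 2.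
- Heck reaction with methyl acrylate (Pd(OAc)2, P(o-tol)3, Et3N, DMF, 100 °C) gives the cinnamate F3.
- Hydrogenation (H2, Pd/C, EtOAc, rt) gives the propanoate F4.
- DMF-DMA in toluene at 100 °C gives the enaminone F5.
- Conc. HCl in CH2Cl2 closes this enaminone to the chromone, and the fallback comes back to the route at 7.

Further compounds
F1 | step 6 | racemic methyl 3-[2-[3,5-dimethoxy-4-(pivaloyloxy)phenyl]-8-methoxy-4-oxo-3,4-dihydro-2H-chromen-6-yl]propanoate | COC(=O)CCc1cc(OC)c2OC(CC(=O)c2c1)c1cc(OC)c(OC(=O)C(C)(C)C)c(OC)c1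
F2 | step 6 | methyl 3-[(2R,4R)-2-[3,5-dimethoxy-4-(pivaloyloxy)phenyl]-4-hydroxy-8-methoxy-3,4-dihydro-2H-chromen-6-yl]propanoate (2,4-cis) | COC(=O)CCc1cc(OC)c2O[C@H](C[C@@H](O)c2c1)c1cc(OC)c(OC(=O)C(C)(C)C)c(OC)c1
F3 | step 3 | methyl (E)-3-(3-acetyl-4-hydroxy-5-methoxyphenyl)prop-2-enoate | COC(=O)/C=C/c1cc(OC)c(O)c(C(C)=O)c1
F4 | step 3 | methyl 3-(3-acetyl-4-hydroxy-5-methoxyphenyl)propanoate | COC(=O)CCc1cc(OC)c(O)c(C(C)=O)c1
F5 | step 3 | methyl 3-[3-[(E)-3-(dimethylamino)prop-2-enoyl]-4-hydroxy-5-methoxyphenyl]propanoate | COC(=O)CCc1cc(OC)c(O)c(C(=O)/C=C/N(C)C)c1
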